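The route rests on cutting the C1'–C2' bond of the C8 side chain. In ring A, C8 bears the C1' methylene beside the oxygenated C7, exactly what capture of an ortho-quinone methide (carbonyl at C7, exocyclic CH2 on C8) would leave. In one operation the key step adds the chiral enamine of 5-methylhex-5-enal to that methide, fixes C2' and ties O7 to the aldehyde carbon as a chroman-2-ol ring. This temporary ring later steers prenylation of C8 anti to the C2' chain, and the aldehyde carbon ends as the isopropenyl group. The precursor is the complete (2R,3S)-chromanone with the (S)-ester chain at C6 and CH2NMe2 at C8, quaternised in the flask.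

Key step: step 10

Remark: locants in the Why lines follow the chromanone numbering of the target (O1, C2–C4, C4a, C5–C8, C8a; ring A is the carbocycle; C1'–C5' is the C8 chain); the facial sense of the copper hydride reduction (step 3), of the quinine cyclisation (step 5) and of the enamine addition (step 10) is assumed from the accepted models for these catalysts, and the antipodal ligand, quinidine or the (R)-catalyst would be used if a sense proved opposite.

Step 1
Reactants: 1 phloroglucinol; 2 ethyl 3-oxohexanoate
Product: 3 5,7-dihydroxy-4-propylcoumarin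
Conditions: conc. H2SO4, 0 °C → rt
Reagents that add atoms: none
Why: Pechmann condensation: acid-promoted transesterification and ring closure of the ketone onto the electron-rich ring should give the coumarin, and the threefold symmetry of 1 leaves no regiochemical choice.

Step 2
Reactants: 3 5,7-dihydroxy-4-propylcoumarin
Product: 4 5,7-bis(tert-butyldimethylsilyloxy)-4-propylcoumarin
Conditions: t-BuMe2SiCl (2.5 equiv), imidazole, DMF, rt
Reagents that add atoms: tert-butyldimethylsilyl chloride, CC(C)(C)[Si](C)(C)Cl
Why: Imidazole-promoted silylation of both phenols (silyl ether formation) removes the acidic protons that would quench the copper hydride of step 3 and turn the enoate into an unreactive phenoxide.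

Step 3
Reactants: 4 5,7-bis(tert-butyldimethylsilyloxy)-4-propylcoumarin
Product: 6 (4S)-5,7-dihydroxy-4-propylchroman-2-one, via bis-silyl dihydrocoumarin 5 (not isolated)
Conditions: Cu(OAc)2·H2O (5 mol%), (R)-5,5'-bis[bis(3,5-di-tert-butyl-4-methoxyphenyl)phosphino]-4,4'-bi-1,3-benzodioxole (5 mol%), (EtO)2MeSiH (1.5 equiv), t-BuOH (1.5 equiv), toluene, rt; then Bu4NF, AcOH, THF, 0 °C
Reagents that add atoms: none
Why: Asymmetric conjugate reduction of a 4-substituted coumarin by a bisphosphine-ligated copper hydride (a known reaction of this substrate class) should deliver hydride to one face of C4 under control of the chiral ligand and so set the (S) centre, t-BuOH protonates the copper enolate, and buffered fluoride then cleaves both aryl silyl ethers without opening the lactone.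

Step 4
Reactants: 6 (4S)-5,7-dihydroxy-4-propylchroman-2-one; 7 tigloyl chloride
Product: 8 (4S)-5,7-dihydroxy-8-[(E)-2-methylbut-2-enoyl]-4-propylchroman-2-one
Conditions: AlCl3 (3.5 equiv), PhNO2, 0 °C → rt
Reagents that add atoms: none
Why: Friedel–Crafts acylation should take place at C8 of the dihydrocoumarin, which is ortho to 7-OH and para to 5-OH and is the site acyl chlorides attack in 5,7-dihydroxy benzopyranones (the 5-OH side is crowded by the C4 propyl group), and an acyl group beside the lactone oxygen leaves 7-OH as the only phenol able to reach the enone; any C6 isomer is removed by chromatography.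

Step 5
Reactants: 8 (4S)-5,7-dihydroxy-8-[(E)-2-methylbut-2-enoyl]-4-propylchroman-2-one
Product: 9 tricyclic lactone with cis-(2R,3S)-2,3-dimethylchromanone ring
Conditions: (−)-quinine (20 mol%), PhCl, rt
Reagents that add atoms: none
Why: Cinchona-alkaloid-catalysed intramolecular oxa-Michael addition (6-endo-trig) of the ortho-tigloyl phenol: the quinuclidine nitrogen activates the phenol, the ion-paired catalyst selects the enone face so that the O-bearing carbon becomes (R), and the quinuclidinium proton is delivered to the enol to give the kinetic cis-dimethyl arrangement (α-carbon S), as known for 7-hydroxy-8-tigloyl benzopyranones.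

Step 6
Reactants: 9 tricyclic lactone with cis-(2R,3S)-2,3-dimethylchromanone ring
Product: 10 methyl (3S)-3-[(2R,3S)-5,7-dihydroxy-2,3-dimethyl-4-oxochroman-6-yl]hexanoate
Conditions: MeOH, H2SO4 (10 mol%), rt
Reagents that add atoms: methanol, CO
Why: Acid-catalysed lactone methanolysis (transesterification) is driven by methanol as solvent and by the strong hydrogen bond of the released 5-OH to the C4 carbonyl, and the absence of base avoids epimerisation at C3 and retro-oxa-Michael opening of the cis-chromanone.

Step 7
Reactants: 10 methyl (3S)-3-[(2R,3S)-5,7-dihydroxy-2,3-dimethyl-4-oxochroman-6-yl]hexanoate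
Product: 11 methyl (3S)-3-[(2R,3S)-8-(dimethylaminomethyl)-5,7-dihydroxy-2,3-dimethyl-4-oxochroman-6-yl]hexanoate
Conditions: Me2NH (40% in H2O, 1.1 equiv), CH2O (37% in H2O, 1.1 equiv), EtOH, 0 °C → rt
Reagents that add atoms: formaldehyde, C=O; dimethylamine, CNC
Why: Phenol Mannich reaction (aminomethylation): the iminium ion attacks C8, the only unsubstituted carbon of ring A and ortho to 7-OH, so no regiochemical choice remains.

Step 8
Reactants: 12 methyl 5-oxohexanoate
Product: 13 methyl 5-methylhex-5-enoate
Conditions: Ph3PCH3Br, KOt-Bu, THF, 0 °C → rt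
Reagents that add atoms: methyltriphenylphosphonium bromide, C[P+](c1ccccc1)(c1ccccc1)c1ccccc1.[Br-]
Why: Wittig methylenation converts the ketone into the 1,1-disubstituted alkene while the less electrophilic methyl ester is untouched.

Step 9
Reactants: 13 methyl 5-methylhex-5-enoate
Product: 14 5-methylhex-5-enal
Conditions: i-Bu2AlH (1.05 equiv), CH2Cl2, −78 °C; aq. KNaC4H4O6 work-up
Reagents that add atoms: none
Why: Partial reduction of the ester with i-Bu2AlH at −78 °C stops at the aluminium hemiacetal, which releases the aldehyde only on aqueous work-up.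

Step 10
Reactants: 11 methyl (3S)-3-[(2R,3S)-8-(dimethylaminomethyl)-5,7-dihydroxy-2,3-dimethyl-4-oxochroman-6-yl]hexanoate; 14 5-methylhex-5-enal
Product: 19 tricyclic chroman-2-ol lactol with (R)-C2' (both anomers), via ammonium iodide 15 (not isolated), via quinone methide 16 (not isolated), via enamine 17 (not isolated), via hydroxy aldehyde 18 (not isolated)
Conditions: MeI (1.1 equiv), MeCN, rt, then evaporation; 14 (3 equiv), (S)-α,α-diphenylprolinol trimethylsilyl ether (20 mol%), Na2CO3 (2 equiv), CH2Cl2, 0 °C → rt
Reagents that add atoms: none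
Why: N-Methylation turns the amine into a trimethylammonium leaving group, carbonate deprotonates 7-OH and loss of NMe3 (which, unlike Me2NH, cannot form a competing achiral enamine) gives ortho-quinone methide 16 with C7=O and C8=CH2. The E-enamine 17 adds through its nucleophilic carbon to the exocyclic CH2 in a Michael addition driven by rearomatisation of ring A (C1'–C2' bond), and hydrolysis of the iminium ion returns the catalyst and gives aldehyde 18. The 7-OH then adds to the aldehyde carbon in a 6-exo-trig hemiacetalisation that closes the chroman-2-ol ring, so the whole is a formal [4+2] of a known type, the diarylprolinol silyl ether catalysed addition of aldehydes to ortho-quinone methides generated in situ. C2' is set by the catalyst: its CPh2(OSiMe3) group blocks one face of the s-trans E-enamine, and the (S)-catalyst is expected to give (R), the same sense as in its Michael additions to nitroalkenes. Only the enamine face has to be controlled because the electrophilic carbon is an unsubstituted CH2; the substrate secures chemoselectivity because C6 is blocked, the methide offers a single electrophilic carbon and 7-OH is the only hydroxyl within reach of the aldehyde, while the anomeric carbon is left as a mixture that disappears later.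

Step 11
Reactants: 19 tricyclic chroman-2-ol lactol with (R)-C2' (both anomers)
Product: 20 tricyclic methyl acetal (both anomers)
Conditions: MeOH, pyridinium p-toluenesulfonate (10 mol%), rt
Reagents that add atoms: methanol, CO
Why: Acid-catalysed acetalisation of the lactol through its cyclic oxocarbenium ion (Fischer-type glycosidation) caps the hemiacetal so that base cannot open it, and the weak acid should leave the 1,1-disubstituted alkene and the C2' centre untouched.

Step 12
Reactants: 20 tricyclic methyl acetal (both anomers); 21 prenyl bromide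
Product: 22 C8-prenylated dearomatised acetal with prenyl trans to the C2' chain
Conditions: NaOMe (1.0 equiv), MeOH, 0 °C; then 21 (3 equiv), 0 °C → rt
Reagents that add atoms: none
Why: Alkylative dearomatisation (C-alkylation of a phloroglucinol-type phenoxide): the 5-phenoxide is chelated to C4=O, flanked on both sides and solvated by methanol, so carbon attack should go to C8, which is para to O5, activated by O7 and O1 and less hindered than C6; the new bond must form perpendicular to ring A and therefore axial on the fused dihydropyran, and attack on the face that keeps the C2' chain equatorial in a chair-like transition state (no 1,3-diaxial prenyl/chain contact) places prenyl trans to that chain and so sets C8.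

Step 13
Reactants: 22 C8-prenylated dearomatised acetal with prenyl trans to the C2' chain
Product: 23 aldehyde with free enolised β-diketone
Conditions: 1 M aq. HCl, THF, 0 °C
Reagents that add atoms: water, O
Why: Hydrolysis of a vinylogous acylal: after dearomatisation O7 belongs to a vinylogous ester, so the C–O7 bond ionises under mild aqueous acid and water converts the oxocarbenium ion into the aldehyde and the enolised β-diketone, cold enough not to epimerise C2'.

Step 14
Reactants: 23 aldehyde with free enolised β-diketone
Product: 24 secondary alcohol (both carbinol epimers)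
Conditions: MeMgBr (3 equiv), THF, −78 °C; aq. NH4Cl
Reagents that add atoms: methylmagnesium bromide, C[Mg]Br
Why: Grignard addition to the aldehyde: the first equivalent turns the acidic enol into a delocalised magnesium enolate that shields the ring carbonyls and C3–H, the aldehyde reacts far faster than the methyl ester at −78 °C, and the configuration of the new carbinol is irrelevant because it is oxidised next.

Step 15
Reactants: 24 secondary alcohol (both carbinol epimers)
Product: 25 methyl ketone
Conditions: Pr4N[RuO4] (5 mol%), N-methylmorpholine N-oxide (1.5 equiv), 4 Å molecular sieves, CH2Cl2, rt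
Reagents that add atoms: none
Why: Ley–Griffith oxidation: catalytic perruthenate with the N-oxide as terminal oxidant converts the secondary alcohol into the methyl ketone under neutral, buffered conditions that should leave the three alkenes and the enolised ring alone.

Step 16
Reactants: 25 methyl ketone
Product: 26 methyl ester of the target
Conditions: Ph3PCH3Br (4 equiv), KOt-Bu (3.8 equiv), THF, 0 °C → rt
Reagents that add atoms: methyltriphenylphosphonium bromide, C[P+](c1ccccc1)(c1ccccc1)c1ccccc1.[Br-]
Why: Wittig methylenation with excess ylide: the first equivalent deprotonates the enol, whose anion protects the ring carbonyls and C3–H, and the methyl ketone is converted into the isopropenyl group while the methyl ester is inert.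

Step 17
Reactants: 26 methyl ester of the target
Product: 27 CNP0294320.1
Conditions: LiOH (5 equiv), THF–MeOH–H2O, 0 °C → rt; then 1 M HCl to pH 3, 0 °C
Reagents that add atoms: lithium hydroxide, [Li+].[OH-]
Why: Ester saponification: hydroxide cleaves the methyl ester while the ring is protected as its enolate, and cold, brief acidification liberates the acid without acid-promoted cyclisation of the enol onto the alkenes.

Compound list

1 | phloroglucinol (benzene-1,3,5-triol) | Oc1cc(O)cc(O)c1 | starting material
2 | ethyl 3-oxohexanoate | CCCC(=O)CC(=O)OCC | starting material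
3 | 5,7-dihydroxy-4-propyl-2H-chromen-2-one | CCCC1=CC(=O)Oc2cc(O)cc(O)c12 | intermediate
4 | 5,7-bis(tert-butyldimethylsilyloxy)-4-propyl-2H-chromen-2-one | CCCC1=CC(=O)Oc2cc(O[Si](C)(C)C(C)(C)C)cc(O[Si](C)(C)C(C)(C)C)c12 | intermediate
5 | (4S)-5,7-bis(tert-butyldimethylsilyloxy)-4-propylchroman-2-one | CCC[C@H]1CC(=O)Oc2cc(O[Si](C)(C)C(C)(C)C)cc(O[Si](C)(C)C(C)(C)C)c12 | intermediate
6 | (4S)-5,7-dihydroxy-4-propylchroman-2-one | CCC[C@H]1CC(=O)Oc2cc(O)cc(O)c12 | intermediate
7 | tigloyl chloride, (E)-2-methylbut-2-enoyl chloride | C/C=C(\C)C(=O)Cl | starting material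
8 | (4S)-5,7-dihydroxy-8-[(E)-2-methylbut-2-enoyl]-4-propylchroman-2-one | CCC[C@H]1CC(=O)Oc2c(C(=O)/C(C)=C/C)c(O)cc(O)c12 | intermediate
9 | (4S,8R,9S)-5-hydroxy-8,9-dimethyl-4-propyl-3,4,8,9-tetrahydro-2H,10H-pyrano[2,3-f]chromene-2,10-dione (cis-8,9-dimethyl) | CCC[C@H]1CC(=O)Oc2c3C(=O)[C@@H](C)[C@@H](C)Oc3cc(O)c12 | intermediate
10 | methyl (3S)-3-[(2R,3S)-5,7-dihydroxy-2,3-dimethyl-4-oxochroman-6-yl]hexanoate | CCC[C@@H](CC(=O)OC)c1c(O)cc2O[C@H](C)[C@H](C)C(=O)c2c1O | intermediate
11 | methyl (3S)-3-[(2R,3S)-8-[(dimethylamino)methyl]-5,7-dihydroxy-2,3-dimethyl-4-oxochroman-6-yl]hexanoate | CN(C)Cc1c(O)c([C@@H](CCC)CC(=O)OC)c(O)c2c1O[C@H](C)[C@H](C)C2=O | intermediate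
12 | methyl 5-oxohexanoate | COC(=O)CCCC(C)=O | starting material
13 | methyl 5-methylhex-5-enoate | COC(=O)CCCC(C)=C | intermediate
14 | 5-methylhex-5-enal | C=C(C)CCCC=O | intermediate
15 | N-methyl quaternary ammonium iodide of 11 (8-CH2NMe3 iodide) | C[N+](C)(C)Cc1c(O)c([C@@H](CCC)CC(=O)OC)c(O)c2c1O[C@H](C)[C@H](C)C2=O.[I-] | intermediate
16 | ortho-quinone methide: methyl (3S)-3-[(2R,3S)-5-hydroxy-2,3-dimethyl-8-methylidene-4,7-dioxo-2,3,7,8-tetrahydro-4H-chromen-6-yl]hexanoate | C=C1C(=O)C([C@@H](CCC)CC(=O)OC)=C(O)C2=C1O[C@H](C)[C@H](C)C2=O | intermediate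
17 | (E)-enamine of 14 with (S)-α,α-diphenylprolinol trimethylsilyl ether | C=C(C)CC/C=C/N1CCC[C@H]1C(c1ccccc1)(c1ccccc1)O[Si](C)(C)C | intermediate
18 | methyl (3S)-3-[(2R,3S)-8-[(2R)-2-formyl-5-methylhex-5-enyl]-5,7-dihydroxy-2,3-dimethyl-4-oxochroman-6-yl]hexanoate | C=C(C)CC[C@H](Cc1c(O)c([C@@H](CCC)CC(=O)OC)c(O)c2c1O[C@H](C)[C@H](C)C2=O)C=O | intermediate
19 | methyl (3S)-3-[(2R,3S,9R)-5,8-dihydroxy-2,3-dimethyl-9-(3-methylbut-3-enyl)-4-oxo-3,4,9,10-tetrahydro-2H,8H-pyrano[2,3-f]chromen-6-yl]hexanoate, both C8 anomers | C=C(C)CC[C@@H]1Cc2c(OC1O)c([C@@H](CCC)CC(=O)OC)c(O)c3c2O[C@H](C)[C@H](C)C3=O | intermediate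
20 | 8-O-methyl acetal of 19 (8-methoxy in place of 8-hydroxy), both C8 anomers | C=C(C)CC[C@@H]1Cc2c(OC1OC)c([C@@H](CCC)CC(=O)OC)c(O)c3c2O[C@H](C)[C@H](C)C3=O | intermediate
21 | prenyl bromide, 1-bromo-3-methylbut-2-ene | CC(C)=CCBr | starting material
22 | dearomatised acetal: 20 carrying a 3-methylbut-2-enyl group on the ring-fusion carbon that bears the ring CH2 (C8 in chromanone numbering), trans to the C2' side chain across the dihydropyran; ring A now a 4,5-dioxo cross-conjugated dienone; both anomers | C=C(C)CC[C@@H]1C[C@@]2(CC=C(C)C)C(OC1OC)=C([C@@H](CCC)CC(=O)OC)C(=O)C3=C2O[C@H](C)[C@H](C)C3=O | intermediate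
23 | methyl (3S)-3-[(2R,3S,8R)-8-[(2R)-2-formyl-5-methylhex-5-enyl]-5-hydroxy-2,3-dimethyl-8-(3-methylbut-2-enyl)-4,7-dioxo-2,3,7,8-tetrahydro-4H-chromen-6-yl]hexanoate | C=C(C)CC[C@H](C[C@@]1(CC=C(C)C)C(=O)C([C@@H](CCC)CC(=O)OC)=C(O)C2=C1O[C@H](C)[C@H](C)C2=O)C=O | intermediate
24 | methyl (3S)-3-[(2R,3S,8R)-5-hydroxy-8-[(2R)-2-(1-hydroxyethyl)-5-methylhex-5-enyl]-2,3-dimethyl-8-(3-methylbut-2-enyl)-4,7-dioxo-2,3,7,8-tetrahydro-4H-chromen-6-yl]hexanoate, both carbinol epimers | C=C(C)CC[C@H](C[C@@]1(CC=C(C)C)C(=O)C([C@@H](CCC)CC(=O)OC)=C(O)C2=C1O[C@H](C)[C@H](C)C2=O)C(C)O | intermediate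
25 | methyl (3S)-3-[(2R,3S,8R)-8-[(2R)-2-acetyl-5-methylhex-5-enyl]-5-hydroxy-2,3-dimethyl-8-(3-methylbut-2-enyl)-4,7-dioxo-2,3,7,8-tetrahydro-4H-chromen-6-yl]hexanoate | C=C(C)CC[C@H](C[C@@]1(CC=C(C)C)C(=O)C([C@@H](CCC)CC(=O)OC)=C(O)C2=C1O[C@H](C)[C@H](C)C2=O)C(C)=O | intermediate
26 | methyl (3S)-3-[(2R,3S,8R)-5-hydroxy-2,3-dimethyl-8-[(2R)-5-methyl-2-(prop-1-en-2-yl)hex-5-enyl]-8-(3-methylbut-2-enyl)-4,7-dioxo-2,3,7,8-tetrahydro-4H-chromen-6-yl]hexanoate | C=C(C)CC[C@H](C[C@@]1(CC=C(C)C)C(=O)C([C@@H](CCC)CC(=O)OC)=C(O)C2=C1O[C@H](C)[C@H](C)C2=O)C(=C)C | intermediate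
27 | CNP0294320.1, (3S)-3-[(2R,3S,8R)-5-hydroxy-2,3-dimethyl-8-[(2R)-5-methyl-2-(prop-1-en-2-yl)hex-5-enyl]-8-(3-methylbut-2-enyl)-4,7-dioxo-2,3,7,8-tetrahydro-4H-chromen-6-yl]hexanoic acid | C=C(C)CC[C@H](C[C@@]1(CC=C(C)C)C(=O)C([C@@H](CCC)CC(=O)O)=C(O)C2=C1O[C@H](C)[C@H](C)C2=O)C(=C)C | target

Total step count: 17. Longest linear sequence: 15 steps (steps 1–7 and 10–17, from 1); the aldehyde branch (steps 8–9) is two steps.

Steps most likely to fail

Step 10. The quinone methide may be lost to self-condensation or to alkylation of the catalyst nitrogen before the enamine captures it, and the enamine face may be poorly discriminated. The fallback sets the stereocenter with a covalently bound auxiliary instead of a catalyst; it sets out from aldehyde 14 and ammonium iodide 15 and rejoins the route at 19. Aldehyde 14 would be condensed with (R)-1-amino-2-(methoxymethyl)pyrrolidine to give the RAMP hydrazone F1. F1 would be deprotonated with LiN(i-Pr)2 in THF at −78 °C and 15 added to an excess of the azaenolate. The first equivalents act as base and release quinone methide 16, which is then alkylated at its CH2, the auxiliary directing the electrophile to the face that gives (R) at C2', to give the alkylated hydrazone F2. Two-phase hydrolysis with aqueous oxalic acid would cleave the hydrazone, and the freed aldehyde closes to lactol 19.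

Step 12. Alkylation may take place on O5 or on C6 instead of C8, and attack may occur on both faces of ring A. The fallback places the prenyl group on oxygen first and moves it to carbon by sigmatropic shifts; it sets out from 20 and rejoins at 22. Phenol 20 would be O-alkylated with 21 under conditions that favour oxygen (K2CO3, DMF) to give the aryl prenyl ether F3. Heating F3 in toluene should trigger an aromatic Claisen shift to C6 and, because C6 is fully substituted, a following Cope shift to C8, which restores the normal prenyl orientation and delivers dienone 22. The second shift also has to bring carbon in perpendicular to ring A and is subject to the same preference for the face anti to the C2' chain.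

Step 3. Hydride delivery to the lactone β-carbon, which is flanked by the neighbouring silyloxy group and deactivated by two oxygen donors, may stall, or the lactone may be reduced further to the lactol. The fallback makes the stereocenter by C–C instead of C–H bond formation; it sets out from 1 and rejoins at 6. Phloroglucinol 1 would be converted into 3,5-dimethoxyphenol F4 (MeOH, H2SO4). F4 and (E)-hex-2-enal would undergo the amine-catalysed Friedel–Crafts alkylation with hemiacetal closure (diarylprolinol silyl ether, iminium activation, catalyst enantiomer chosen by the shielding model to give 4S) to give (4S)-5,7-dimethoxy-4-propylchroman-2-ol F5. Oxidation with C5H5NH[CrO3Cl] would give (4S)-5,7-dimethoxy-4-propylchroman-2-one F6, and BBr3 would cleave both methyl ethers to give 6.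

Further compounds

F1 | step 10 | RAMP hydrazone of 5-methylhex-5-enal | C=C(C)CCC/C=N/N1CCC[C@@H]1COC
F2 | step 10 | RAMP hydrazone of aldehyde 18 (alkylated hydrazone, C2' R) | C=C(C)CC[C@H](Cc1c(O)c([C@@H](CCC)CC(=O)OC)c(O)c2c1O[C@H](C)[C@H](C)C2=O)/C=N/N1CCC[C@@H]1COC
F3 | step 12 | 5-O-(3-methylbut-2-enyl) ether of 20 (aryl prenyl ether) | C=C(C)CC[C@@H]1Cc2c(OC1OC)c([C@@H](CCC)CC(=O)OC)c(OCC=C(C)C)c3c2O[C@H](C)[C@H](C)C3=O
F4 | step 3 | 3,5-dimethoxyphenol | COc1cc(O)cc(OC)c1
F5 | step 3 | (4S)-5,7-dimethoxy-4-propylchroman-2-ol (both anomers) | CCC[C@H]1CC(O)Oc2cc(OC)cc(OC)c12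
F6 | step 3 | (4S)-5,7-dimethoxy-4-propylchroman-2-one | CCC[C@H]1CC(=O)Oc2cc(OC)cc(OC)c12
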